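Ring A is disconnected across C8–C8a to a squarate-derived 4-hydroxycyclobutenone. Heating this precursor opens the four-membered ring to a dienylketene that recloses as a benzene ring, so one operation delivers ring A with O5, O6, O7 and O1 (on C5, C6, C7 and C8a) each from a different source and the acetyl precursor already on C4a; the step exploits the para C6–O/C8a–O hydroquinone pattern of ring A. The precursor is a racemic cyclobutenone carrying a benzyloxy group, a 1-ethoxyvinyl group on the ring alkene, and a carbinol carbon bearing hydroxyl and 1-tert-butoxyvinyl. A Baker–Venkataraman-type flavone synthesis, O7 sulfation and one hydrogenolysis finish the route.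

Key step: step 4

Remark: ring A atoms carry flavone numbers (C4a, C5 to C8, C8a, O1) in every intermediate.
Remark: the target is drawn as the free hydrogen sulfate; the sulfate is carried as its potassium salt and protonated only in the last operation, cold, because aryl hydrogen sulfates hydrolyse in concentrated acidic solution.
Remark: benzyl alcohol and benzyl bromide are treated as reagents; 3,4-bis(benzyloxy)benzoic acid is taken as a commercial starting material.

Step 1
Reactants: 1 squaric acid
Product: 2 3,4-bis(benzyloxy)cyclobut-3-ene-1,2-dione (dibenzyl squarate)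
Conditions: BnOH (2.5 equiv), toluene, reflux, Dean–Stark trap
Reagents that add atoms: benzyl alcohol, OCc1ccccc1
Why: Squaric acid is a strong vinylogous carboxylic acid that catalyses its own Fischer-type esterification with a primary alcohol once water is removed azeotropically, the usual way to dialkyl squarates.

Step 2
Reactants: 2 dibenzyl squarate; 3 ethyl vinyl ether
Product: 7 3-(benzyloxy)-4-(1-ethoxyvinyl)cyclobut-3-ene-1,2-dione, via 1-ethoxyvinyllithium 4 (not isolated), via lithium alkoxide adduct 5 (not isolated), via trifluoroacetate ester 6 (not isolated)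
Conditions: 3 (1.3 equiv), t-BuLi (1.15 equiv), THF, −78 to 0 °C; cannulate into 2, THF, −78 °C; (CF3CO)2O (1.3 equiv), −78 °C; pour into cold aq. NaHCO3
Reagents that add atoms: water, O
Why: α-Lithiation of the vinyl ether gives an acyl-anion equivalent that undergoes organolithium 1,2-addition to one of the two equivalent squarate carbonyls, and O-trifluoroacetylation of the alkoxide triggers allylic ionisation to a benzyloxy-stabilised cyclobutenyl cation whose hydrolysis on basic work-up expels benzyl alcohol (the anhydride-induced squarate-to-cyclobutenedione transposition).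

Step 3
Reactants: 7 3-(benzyloxy)-4-(1-ethoxyvinyl)cyclobut-3-ene-1,2-dione; 8 tert-butyl vinyl ether
Product: 11 3-(benzyloxy)-4-(1-tert-butoxyvinyl)-2-(1-ethoxyvinyl)-4-hydroxycyclobut-2-en-1-one (racemic), via 1-tert-butoxyvinyllithium 9 (not isolated), via lithium alkoxide 10 (not isolated)
Conditions: 8 (1.2 equiv), t-BuLi (1.1 equiv), THF, −78 to 0 °C; then 7, THF, −78 °C; cold aq. NH4Cl (neutral work-up)
Reagents that add atoms: none
Why: α-Lithiation of an alkyl vinyl ether followed by organolithium 1,2-addition, in which the carbonyl next to the benzyloxy-bearing carbon reacts as a ketone while the other is deactivated as a vinylogous ester, so the carbinol carbon (future C6) should form next to the benzyloxy carbon (future C5); the new stereocentre is formed racemic and is erased in step 4.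

Step 4
Reactants: 11 3-(benzyloxy)-4-(1-tert-butoxyvinyl)-2-(1-ethoxyvinyl)-4-hydroxycyclobut-2-en-1-one
Product: 14 3-(benzyloxy)-5-tert-butoxy-2-(1-ethoxyvinyl)benzene-1,4-diol, via dienylketene 12 (not isolated), via cyclohexadienone 13 (not isolated)
Conditions: degassed toluene (0.02 M), 110 °C, argon, base-washed glassware; crude 14 is taken on under argon
Reagents that add atoms: none
Why: Thermal conrotatory four-electron opening of the bond between the carbonyl carbon and the carbinol carbon gives the (Z)-dienylketene 12, disrotatory six-electron closure between the ketene carbon and the terminal CH2 of the tert-butoxyvinyl group forms C8–C8a, and enolisation of cyclohexadienone 13 should give hydroquinone 14. This is the Moore rearrangement of 4-alkenyl-4-hydroxycyclobutenones to hydroquinones, applied here to a new pair of alkoxyvinyl substituents. Ring A closes as a six-membered carbocycle by 6π electrocyclisation and aromatisation makes the closure irreversible; no stereocentre is created and the racemic carbinol centre disappears. The step needs torquoselectivity, which the carbinol hydroxyl secures: as a lone-pair donor it rotates outward and so turns the tert-butoxyvinyl group inward, next to the ketene. It also needs the right alkene to close: the 1-ethoxyvinyl group sits on the ketene α-carbon and could only close a four-membered ring, a reversible path back to a cyclobutenone, so it should be carried through unchanged. High dilution and exclusion of oxygen keep the ketene from bimolecular capture and the hydroquinone from oxidation.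

Step 5
Reactants: 14 3-(benzyloxy)-5-tert-butoxy-2-(1-ethoxyvinyl)benzene-1,4-diol
Product: 15 1-[2-(benzyloxy)-4-tert-butoxy-3,6-dihydroxyphenyl]ethan-1-one
Conditions: 0.1 M aq. oxalic acid/THF (1:4), 0 °C to rt, argon
Reagents that add atoms: water, O
Why: Acid-catalysed enol ether hydrolysis (C-protonation, oxocarbenium ion, hemiketal collapse) is far faster than cleavage of an aryl benzyl or aryl tert-butyl ether, so dilute acid should unmask only the acetyl group on C4a.

Step 6
Reactants: 15 1-[2-(benzyloxy)-4-tert-butoxy-3,6-dihydroxyphenyl]ethan-1-one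
Product: 16 1-[2,3-bis(benzyloxy)-4-tert-butoxy-6-hydroxyphenyl]ethan-1-one
Conditions: BnBr (1.05 equiv), K2CO3 (1.2 equiv), degassed acetone, rt to 40 °C, argon
Reagents that add atoms: benzyl bromide, BrCc1ccccc1
Why: Williamson ether synthesis in which the hydroxyl on C8a is held in a hydrogen bond to the acetyl carbonyl and is a poor nucleophile, so one equivalent of halide with a weak base should alkylate only O6, as in the standard monobenzylation of 2,5-dihydroxyacetophenones.

Step 7
Reactants: 17 3,4-bis(benzyloxy)benzoic acid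
Product: 18 3,4-bis(benzyloxy)benzoyl chloride
Conditions: (COCl)2 (1.3 equiv), cat. DMF, CH2Cl2, 0 °C to rt; evaporate, use crude
Reagents that add atoms: oxalyl chloride, O=C(Cl)C(=O)Cl
Why: Acid chloride formation through the catalytic Vilsmeier-type chloroiminium ion, conditions to which aryl benzyl ethers are inert.

Step 8
Reactants: 16 1-[2,3-bis(benzyloxy)-4-tert-butoxy-6-hydroxyphenyl]ethan-1-one; 18 3,4-bis(benzyloxy)benzoyl chloride
Product: 20 1-[2,3-bis(benzyloxy)-4-tert-butoxy-6-hydroxyphenyl]-3-[3,4-bis(benzyloxy)phenyl]propane-1,3-dione, via dilithium phenolate-enolate 19 (not isolated)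
Conditions: LiN(SiMe3)2 (3.2 equiv), THF, −78 to −10 °C; 18 (1.05 equiv), −78 °C to rt; 1 M HCl to pH 5, 0 °C
Reagents that add atoms: none
Why: Direct form of the Baker–Venkataraman construction: the phenolate-enolate dianion undergoes Claisen-type C-aroylation by the acid chloride (any O-aroyl ester formed rearranges under the same base by the intramolecular acyl shift), and the third equivalent of base takes up the acidic diketone proton.

Step 9
Reactants: 20 1-[2,3-bis(benzyloxy)-4-tert-butoxy-6-hydroxyphenyl]-3-[3,4-bis(benzyloxy)phenyl]propane-1,3-dione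
Product: 22 5,6-bis(benzyloxy)-2-[3,4-bis(benzyloxy)phenyl]-7-hydroxy-4H-chromen-4-one, via 7-tert-butoxyflavone 21 (not isolated)
Conditions: CF3CO2H/CH2Cl2 (1:4), 0 °C to rt, argon sweep
Reagents that add atoms: none
Why: Acid-catalysed cyclodehydration of the o-hydroxyaryl 1,3-diketone (second half of the Baker–Venkataraman flavone synthesis) closes ring C through the cyclic hemiketal, and the same acid cleaves the aryl tert-butyl ether by E1 loss of isobutene, whereas aryl benzyl ethers are stable to CF3CO2H at room temperature and the protonated pyranone deactivates ring A towards tert-butylation at C8.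

Step 10
Reactants: 22 5,6-bis(benzyloxy)-2-[3,4-bis(benzyloxy)phenyl]-7-hydroxy-4H-chromen-4-one
Product: 24 potassium 5,6-bis(benzyloxy)-2-[3,4-bis(benzyloxy)phenyl]-4-oxo-4H-chromen-7-yl sulfate, via pyridinium sulfate salt 23 (not isolated)
Conditions: SO3·pyridine (3 equiv), pyridine, rt to 50 °C; then aq. KHCO3, 0 °C; reversed-phase chromatography
Reagents that add atoms: sulfur trioxide–pyridine complex, O=S(=O)([O-])[n+]1ccccc1; potassium hydrogen carbonate, [K+].OC([O-])=O
Why: Sulfation of a phenol by an amine–SO3 complex at O7, the only free hydroxyl, followed by exchange of the pyridinium ion for potassium, which removes a base that would slow the later hydrogenolysis.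

Step 11
Reactants: 24 potassium 5,6-bis(benzyloxy)-2-[3,4-bis(benzyloxy)phenyl]-4-oxo-4H-chromen-7-yl sulfate
Product: 26 6-hydroxyluteolin 7-sulfate [2-(3,4-dihydroxyphenyl)-5,6-dihydroxy-4-oxo-4H-chromen-7-yl hydrogen sulfate], via potassium 6-hydroxyluteolin 7-sulfate 25 (not isolated)
Conditions: H2 (1 atm), Pd/C (10 wt% Pd), degassed MeOH/THF, rt, monitored to avoid reduction of C2=C3; filter under argon; aq. HCl (1.0 equiv), 0 °C; C18 cartridge; lyophilise
Reagents that add atoms: none
Why: Catalytic hydrogenolysis of the four aryl benzyl ethers (O5, O6, O3', O4') leaves the aryl sulfate monoester untouched, since the sulfate anion neither poisons Pd nor is cleaved by H2, and one equivalent of cold mineral acid converts the potassium salt into the hydrogen sulfate.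

Compound list
1 | squaric acid (3,4-dihydroxycyclobut-3-ene-1,2-dione) | O=C1C(O)=C(O)C1=O | starting material
2 | 3,4-bis(benzyloxy)cyclobut-3-ene-1,2-dione (dibenzyl squarate) | O=C1C(=O)C(OCc2ccccc2)=C1OCc1ccccc1 | intermediate
3 | ethyl vinyl ether | C=COCC | starting material
4 | 1-ethoxyvinyllithium | [Li]C(=C)OCC | intermediate
5 | lithium 2,3-bis(benzyloxy)-1-(1-ethoxyvinyl)-4-oxocyclobut-2-en-1-olate (racemic) | [Li+].[O-]C1(C(=C)OCC)C(OCc2ccccc2)=C(OCc2ccccc2)C1=O | intermediate
6 | 2,3-bis(benzyloxy)-1-(1-ethoxyvinyl)-4-oxocyclobut-2-en-1-yl trifluoroacetate (racemic) | O=C(OC1(C(=C)OCC)C(OCc2ccccc2)=C(OCc2ccccc2)C1=O)C(F)(F)F | intermediate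
7 | 3-(benzyloxy)-4-(1-ethoxyvinyl)cyclobut-3-ene-1,2-dione | C=C(OCC)C1=C(OCc2ccccc2)C(=O)C1=O | intermediate
8 | tert-butyl vinyl ether | C=COC(C)(C)C | starting material
9 | 1-tert-butoxyvinyllithium | [Li]C(=C)OC(C)(C)C | intermediate
10 | lithium 2-(benzyloxy)-1-(1-tert-butoxyvinyl)-3-(1-ethoxyvinyl)-4-oxocyclobut-2-en-1-olate (racemic) | [Li+].[O-]C1(C(=C)OC(C)(C)C)C(OCc2ccccc2)=C(C(=C)OCC)C1=O | intermediate
11 | 3-(benzyloxy)-4-(1-tert-butoxyvinyl)-2-(1-ethoxyvinyl)-4-hydroxycyclobut-2-en-1-one (racemic) | C=C(OCC)C1=C(OCc2ccccc2)C(O)(C(=C)OC(C)(C)C)C1=O | intermediate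
12 | (3Z)-3-(benzyloxy)-5-tert-butoxy-2-(1-ethoxyvinyl)-4-hydroxyhexa-1,3,5-trien-1-one (dienylketene) | O=C=C(C(=C)OCC)/C(OCc1ccccc1)=C(/O)C(=C)OC(C)(C)C | intermediate
13 | 3-(benzyloxy)-5-tert-butoxy-2-(1-ethoxyvinyl)-4-hydroxycyclohexa-2,4-dien-1-one | O=C1CC(OC(C)(C)C)=C(O)C(OCc2ccccc2)=C1C(=C)OCC | intermediate
14 | 3-(benzyloxy)-5-tert-butoxy-2-(1-ethoxyvinyl)benzene-1,4-diol | C=C(OCC)c1c(O)cc(OC(C)(C)C)c(O)c1OCc1ccccc1 | intermediate
15 | 1-[2-(benzyloxy)-4-tert-butoxy-3,6-dihydroxyphenyl]ethan-1-one | CC(=O)c1c(O)cc(OC(C)(C)C)c(O)c1OCc1ccccc1 | intermediate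
16 | 1-[2,3-bis(benzyloxy)-4-tert-butoxy-6-hydroxyphenyl]ethan-1-one | CC(=O)c1c(O)cc(OC(C)(C)C)c(OCc2ccccc2)c1OCc1ccccc1 | intermediate
17 | 3,4-bis(benzyloxy)benzoic acid | O=C(O)c1ccc(OCc2ccccc2)c(OCc2ccccc2)c1 | starting material
18 | 3,4-bis(benzyloxy)benzoyl chloride | O=C(Cl)c1ccc(OCc2ccccc2)c(OCc2ccccc2)c1 | intermediate
19 | dilithium 3,4-bis(benzyloxy)-5-tert-butoxy-2-(1-oxidoethenyl)phenolate | [Li+].[Li+].[O-]C(=C)c1c([O-])cc(OC(C)(C)C)c(OCc2ccccc2)c1OCc1ccccc1 | intermediate
20 | 1-[2,3-bis(benzyloxy)-4-tert-butoxy-6-hydroxyphenyl]-3-[3,4-bis(benzyloxy)phenyl]propane-1,3-dione | O=C(CC(=O)c1ccc(OCc2ccccc2)c(OCc2ccccc2)c1)c1c(O)cc(OC(C)(C)C)c(OCc2ccccc2)c1OCc1ccccc1 | intermediate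
21 | 5,6-bis(benzyloxy)-2-[3,4-bis(benzyloxy)phenyl]-7-tert-butoxy-4H-chromen-4-one | O=c1cc(-c2ccc(OCc3ccccc3)c(OCc3ccccc3)c2)oc2cc(OC(C)(C)C)c(OCc3ccccc3)c(OCc3ccccc3)c12 | intermediate
22 | 5,6-bis(benzyloxy)-2-[3,4-bis(benzyloxy)phenyl]-7-hydroxy-4H-chromen-4-one | O=c1cc(-c2ccc(OCc3ccccc3)c(OCc3ccccc3)c2)oc2cc(O)c(OCc3ccccc3)c(OCc3ccccc3)c12 | intermediate
23 | pyridinium 5,6-bis(benzyloxy)-2-[3,4-bis(benzyloxy)phenyl]-4-oxo-4H-chromen-7-yl sulfate | O=c1cc(-c2ccc(OCc3ccccc3)c(OCc3ccccc3)c2)oc2cc(OS(=O)(=O)[O-])c(OCc3ccccc3)c(OCc3ccccc3)c12.c1cc[nH+]cc1 | intermediate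
24 | potassium 5,6-bis(benzyloxy)-2-[3,4-bis(benzyloxy)phenyl]-4-oxo-4H-chromen-7-yl sulfate | [K+].O=c1cc(-c2ccc(OCc3ccccc3)c(OCc3ccccc3)c2)oc2cc(OS(=O)(=O)[O-])c(OCc3ccccc3)c(OCc3ccccc3)c12 | intermediate
25 | potassium 2-(3,4-dihydroxyphenyl)-5,6-dihydroxy-4-oxo-4H-chromen-7-yl sulfate | [K+].O=c1cc(-c2ccc(O)c(O)c2)oc2cc(OS(=O)(=O)[O-])c(O)c(O)c12 | intermediate
26 | 6-hydroxyluteolin 7-sulfate [2-(3,4-dihydroxyphenyl)-5,6-dihydroxy-4-oxo-4H-chromen-7-yl hydrogen sulfate] | O=c1cc(-c2ccc(O)c(O)c2)oc2cc(OS(=O)(=O)O)c(O)c(O)c12 | target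

Total step count: 11. Longest linear sequence: 10 steps (steps 1 to 6 and 8 to 11, from squaric acid); step 7 is a one-step side branch.

Steps most likely to fail

Step 4 (key step). The ketene may be captured by a hydroxyl group before ring closure, either by lactonisation if the hydroxyl turns inward or by esterification with another molecule. The hot, electron-rich hydroquinone may also be oxidised to a quinone by traces of oxygen. The fallback uses the known siloxy variant of the same ring expansion, so that neither a free carbinol hydroxyl nor a free hydroquinone is present. It sets out from 11: N-(trimethylsilyl)imidazole in CH2Cl2 at rt should give 3-(benzyloxy)-4-(1-tert-butoxyvinyl)-2-(1-ethoxyvinyl)-4-[(trimethylsilyl)oxy]cyclobut-2-en-1-one F1. Heating F1 in degassed toluene at 110 °C should pass through the siloxy dienylketene (3Z)-3-(benzyloxy)-5-tert-butoxy-2-(1-ethoxyvinyl)-4-[(trimethylsilyl)oxy]hexa-1,3,5-trien-1-one F2 and the dienone 3-(benzyloxy)-5-tert-butoxy-2-(1-ethoxyvinyl)-4-[(trimethylsilyl)oxy]cyclohexa-2,4-dien-1-one F3, since the siloxy group is an equally good outward-rotating donor. It should end at the O6-silylated phenol 3-(benzyloxy)-5-tert-butoxy-2-(1-ethoxyvinyl)-4-[(trimethylsilyl)oxy]phenol F4, which is not a hydroquinone and resists air. Dilute aqueous oxalic acid, as in step 5, then cleaves both the O–Si bond and the enol ether, and the route is rejoined at 15.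

Step 2. The trifluoroacetic acid released during ionisation and work-up may protonate the 1-ethoxyvinyl enol ether and hydrolyse it, and a second equivalent of organolithium may add. The fallback replaces addition and rearrangement by a cross-coupling and sets out from 1. Oxalyl chloride with catalytic DMF should give 3,4-dichlorocyclobut-3-ene-1,2-dione F5. One equivalent of benzyl alcohol in CH2Cl2 at 0 °C should replace a single chloride to give 3-(benzyloxy)-4-chlorocyclobut-3-ene-1,2-dione F6. Stille coupling of F6 with commercial tributyl(1-ethoxyvinyl)stannane (Pd(PPh3)4, CuI, dioxane, rt to 50 °C), a known reaction of chlorocyclobutenediones carried out without any acid, should give 7, where the route is rejoined.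

Step 9. The tert-butyl cation may re-attack ring A at C8, and the acid may partly strip the peri benzyl ether on O5, giving mixtures. The fallback drives the peri debenzylation to completion and relies on chelation instead of protection; it sets out from 20. Heating in AcOH/conc. HCl (10:1) at 70 °C should close ring C and remove the tert-butyl group, with chloride trapping the cation, passing through 21 and 22. It should then cleave the O5 benzyl ether selectively, assisted by the protonated C4 carbonyl, to give 6-(benzyloxy)-2-[3,4-bis(benzyloxy)phenyl]-5,7-dihydroxy-4H-chromen-4-one F7. SO3·pyridine in pyridine should sulfate only O7, because the O5 hydroxyl is locked in a hydrogen bond to the C4 carbonyl. This gives pyridinium 6-(benzyloxy)-2-[3,4-bis(benzyloxy)phenyl]-5-hydroxy-4-oxo-4H-chromen-7-yl sulfate F8 and, after aq. KHCO3, potassium 6-(benzyloxy)-2-[3,4-bis(benzyloxy)phenyl]-5-hydroxy-4-oxo-4H-chromen-7-yl sulfate F9. Hydrogenolysis of the three remaining benzyl ethers (H2, Pd/C) rejoins the route at 25, from which the acidification of step 11 releases 26.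

Further compounds
F1 | step 4 | 3-(benzyloxy)-4-(1-tert-butoxyvinyl)-2-(1-ethoxyvinyl)-4-[(trimethylsilyl)oxy]cyclobut-2-en-1-one (racemic) | C=C(OCC)C1=C(OCc2ccccc2)C(O[Si](C)(C)C)(C(=C)OC(C)(C)C)C1=O
F2 | step 4 | (3Z)-3-(benzyloxy)-5-tert-butoxy-2-(1-ethoxyvinyl)-4-[(trimethylsilyl)oxy]hexa-1,3,5-trien-1-one | O=C=C(C(=C)OCC)/C(OCc1ccccc1)=C(/O[Si](C)(C)C)C(=C)OC(C)(C)C
F3 | step 4 | 3-(benzyloxy)-5-tert-butoxy-2-(1-ethoxyvinyl)-4-[(trimethylsilyl)oxy]cyclohexa-2,4-dien-1-one | O=C1CC(OC(C)(C)C)=C(O[Si](C)(C)C)C(OCc2ccccc2)=C1C(=C)OCC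
F4 | step 4 | 3-(benzyloxy)-5-tert-butoxy-2-(1-ethoxyvinyl)-4-[(trimethylsilyl)oxy]phenol | C=C(OCC)c1c(O)cc(OC(C)(C)C)c(O[Si](C)(C)C)c1OCc1ccccc1
F5 | step 2 | 3,4-dichlorocyclobut-3-ene-1,2-dione | O=C1C(Cl)=C(Cl)C1=O
F6 | step 2 | 3-(benzyloxy)-4-chlorocyclobut-3-ene-1,2-dione | O=C1C(Cl)=C(OCc2ccccc2)C1=O
F7 | step 9 | 6-(benzyloxy)-2-[3,4-bis(benzyloxy)phenyl]-5,7-dihydroxy-4H-chromen-4-one | O=c1cc(-c2ccc(OCc3ccccc3)c(OCc3ccccc3)c2)oc2cc(O)c(OCc3ccccc3)c(O)c12
F8 | step 9 | pyridinium 6-(benzyloxy)-2-[3,4-bis(benzyloxy)phenyl]-5-hydroxy-4-oxo-4H-chromen-7-yl sulfate | O=c1cc(-c2ccc(OCc3ccccc3)c(OCc3ccccc3)c2)oc2cc(OS(=O)(=O)[O-])c(OCc3ccccc3)c(O)c12.c1cc[nH+]cc1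
F9 | step 9 | potassium 6-(benzyloxy)-2-[3,4-bis(benzyloxy)phenyl]-5-hydroxy-4-oxo-4H-chromen-7-yl sulfate | [K+].O=c1cc(-c2ccc(OCc3ccccc3)c(OCc3ccccc3)c2)oc2cc(OS(=O)(=O)[O-])c(OCc3ccccc3)c(O)c12
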